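The oxane is disconnected at O1–C6 and C5–Br. The motif C5(H)Br–C6(CH3)2–O1, a secondary bromide beta to the ring oxygen across a gem-dimethyl carbon, is the retron of anti addition of Br+ and a tertiary hydroxyl to a 2-methylpent-2-ene terminus. In one operation the key step closes the oxane (6-endo), forms the C6–O1 and C5–Br bonds and sets C5 by relay from the quaternary carbinol C2. Its precursor is an open-chain tertiary alcohol on a cyclohexane that already carries hydroxyl, bromide and chloride, assembled by an auxiliary aldol, ring-closing metathesis, polarity-reversed halogenation and a chelation-controlled Grignard addition.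

Key step: step 11

Remark: oxane locants are those of the target name (O1, quaternary C2, C5 bearing bromine, gem-dimethyl C6); the "alpha face" of the carbocycle is the face that carries the acyl group (later the side chain) and the secondary hydroxyl; the dihalide equilibrium of step 7 is assumed to lie on the diequatorial side.

Step 1
Reactants: 1 (4R)-4-benzyl-1,3-oxazolidin-2-one; 2 pent-4-enoyl chloride
Product: 3 (4R)-4-benzyl-3-(pent-4-enoyl)-1,3-oxazolidin-2-one
Conditions: Et3N, DMAP (cat.), CH2Cl2, 0 °C → rt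
Reagents that add atoms: none
Why: N-acylation of the oxazolidinone by the acid chloride under nucleophilic catalysis is routine and leaves the auxiliary stereocenter untouched.

Step 2
Reactants: 4 3-methylbut-3-en-1-ol
Product: 5 3-methylbut-3-enal
Conditions: Dess–Martin periodinane, CH2Cl2, 0 °C; cold filtered solution used at once
Reagents that add atoms: none
Why: Dess–Martin oxidation of the homoallylic primary alcohol is fast and nearly neutral, so the β,γ-unsaturated aldehyde should survive without conjugation if kept cold and used directly.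

Step 3
Reactants: 3 (4R)-4-benzyl-3-(pent-4-enoyl)-1,3-oxazolidin-2-one; 5 3-methylbut-3-enal
Product: 8 (4R)-4-benzyl-3-[(2R,3S)-3-hydroxy-5-methyl-2-(prop-2-en-1-yl)hex-5-enoyl]-1,3-oxazolidin-2-one, via Z-dibutylboron enolate 6 (not isolated), via dibutylboron aldolate 7 (not isolated)
Conditions: Bu2BOTf, i-Pr2NEt, CH2Cl2, −78 → 0 °C; 5, −78 → 0 °C; then pH 7 buffer, MeOH, 30% H2O2, 0 °C
Reagents that add atoms: none
Why: Evans syn aldol reaction, in which the Z-boron enolate reacts through a closed chair transition state on the enolate face opposite the benzyl group, so that both new stereocenters should be set as (2R,3S) with a syn relationship.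

Step 4
Reactants: 8 (4R)-4-benzyl-3-[(2R,3S)-3-hydroxy-5-methyl-2-(prop-2-en-1-yl)hex-5-enoyl]-1,3-oxazolidin-2-one
Product: 9 (4R)-4-benzyl-3-{[(1R,6S)-6-hydroxy-4-methylcyclohex-3-en-1-yl]carbonyl}-1,3-oxazolidin-2-one
Conditions: second-generation Grubbs catalyst RuCl2(=CHPh)(PCy3)(H2IMes) (3 mol%), CH2Cl2 (0.01 M), 40 °C
Reagents that add atoms: none
Why: Ring-closing metathesis of the monosubstituted and the 1,1-disubstituted alkene closes the trisubstituted cyclohexene with loss of ethene, and the syn aldol relationship becomes a cis arrangement of acyl and hydroxyl groups without touching a stereocenter.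

Step 5
Reactants: 9 (4R)-4-benzyl-3-{[(1R,6S)-6-hydroxy-4-methylcyclohex-3-en-1-yl]carbonyl}-1,3-oxazolidin-2-one
Product: 10 (4R)-4-benzyl-3-{[(1R,2S,4R,5R)-5-chloro-2,4-dihydroxy-4-methylcyclohexyl]carbonyl}-1,3-oxazolidin-2-one
Conditions: NCS (1.1 equiv), acetone/H2O 4:1, 0 °C → rt, dark
Reagents that add atoms: N-chlorosuccinimide O=C1CCC(=O)N1Cl; water O
Why: Chlorohydrin formation by anti addition, in which water opens the chloronium ion at the tertiary carbon by axial attack on the alpha face of the half-chair with equatorial acyl group, so chlorine should end up axial on the opposite face; a direct bromochlorination would follow the same course and put bromine on the wrong face, which is why the halogens enter with reversed polarity.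

Step 6
Reactants: 10 (4R)-4-benzyl-3-{[(1R,2S,4R,5R)-5-chloro-2,4-dihydroxy-4-methylcyclohexyl]carbonyl}-1,3-oxazolidin-2-one
Product: 11 (4R)-4-benzyl-3-{[(1R,2S,4R,5R)-4-bromo-5-chloro-2-hydroxy-4-methylcyclohexyl]carbonyl}-1,3-oxazolidin-2-one
Conditions: TMSBr (3 equiv), CH2Cl2, 0 °C → rt; then H2O
Reagents that add atoms: bromotrimethylsilane C[Si](C)(C)Br
Why: Ionising substitution of the tertiary alcohol by bromide with anchimeric assistance from the antiperiplanar axial chlorine, so bromide should enter axially on the face the oxygen left (retention) and give the trans-diaxial tertiary bromide/secondary chloride, while the secondary hydroxyl is only silylated transiently.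

Step 7
Reactants: 11 (4R)-4-benzyl-3-{[(1R,2S,4R,5R)-4-bromo-5-chloro-2-hydroxy-4-methylcyclohexyl]carbonyl}-1,3-oxazolidin-2-one
Product: 12 (4R)-4-benzyl-3-{[(1R,2S,4S,5S)-5-bromo-4-chloro-2-hydroxy-4-methylcyclohexyl]carbonyl}-1,3-oxazolidin-2-one
Conditions: PhMe, 105 °C, sealed tube, dark
Reagents that add atoms: none
Why: Thermal diaxial-to-diequatorial rearrangement of a vicinal dihalide, in which bromine and chlorine exchange carbons through a bridged ion-pair transition state while each stays on its own ring face, which should place bromine equatorial on the secondary carbon (alpha face) and chlorine equatorial on the tertiary carbon with the methyl group axial.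

Step 8
Reactants: 12 (4R)-4-benzyl-3-{[(1R,2S,4S,5S)-5-bromo-4-chloro-2-hydroxy-4-methylcyclohexyl]carbonyl}-1,3-oxazolidin-2-one
Product: 13 (1R,2S,4S,5S)-5-bromo-4-chloro-2-hydroxy-N-methoxy-N,4-dimethylcyclohexane-1-carboxamide
Conditions: MeNHOMe·HCl (3 equiv), AlMe3 (3 equiv), THF, −20 → 0 °C; then cold 0.5 M HCl
Reagents that add atoms: N,O-dimethylhydroxylamine hydrochloride CNOC.Cl
Why: Aluminium amide transamination of the N-acyloxazolidinone to the Weinreb amide, directed to the exocyclic carbonyl by the free β-hydroxyl, with THF tempering the Lewis acidity so that the tertiary chloride should not ionise and no stereocenter changes.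

Step 9
Reactants: 13 (1R,2S,4S,5S)-5-bromo-4-chloro-2-hydroxy-N-methoxy-N,4-dimethylcyclohexane-1-carboxamide
Product: 14 1-[(1R,2S,4S,5S)-5-bromo-4-chloro-2-hydroxy-4-methylcyclohexyl]ethan-1-one
Conditions: MeMgBr (3 equiv), THF, −78 → 0 °C; then H2O
Reagents that add atoms: methylmagnesium bromide C[Mg]Br
Why: Weinreb ketone synthesis, in which the chelated tetrahedral adduct resists a second addition and the equatorial halides offer no antiperiplanar hydrogen for elimination at low temperature.

Step 10
Reactants: 14 1-[(1R,2S,4S,5S)-5-bromo-4-chloro-2-hydroxy-4-methylcyclohexyl]ethan-1-one; 15 5-bromo-2-methylpent-2-ene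
Product: 17 (1S,2R,4S,5S)-4-bromo-5-chloro-2-[(2S)-2-hydroxy-6-methylhept-5-en-2-yl]-5-methylcyclohexan-1-ol, via (4-methylpent-3-en-1-yl)magnesium bromide 16 (not isolated)
Conditions: 15, Mg, THF, rt (gives 16); 14, Et2O, −78 → −40 °C, 16 (3 equiv); then H2O
Reagents that add atoms: none
Why: Chelation-controlled Grignard addition, in which magnesium bridges the deprotonated cis-β-hydroxyl and the ketone oxygen in a six-membered chelate cis-fused to the cyclohexane and the nucleophile should attack its convex face, anti to the ring carbons, setting the tertiary carbinol as (S).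

Step 11
Reactants: 17 (1S,2R,4S,5S)-4-bromo-5-chloro-2-[(2S)-2-hydroxy-6-methylhept-5-en-2-yl]-5-methylcyclohexan-1-ol
Product: 18 (1S,2R,4S,5S)-4-bromo-2-[(2S,5R)-5-bromo-2,6,6-trimethyloxan-2-yl]-5-chloro-5-methylcyclohexan-1-ol
Conditions: 2,4,4,6-tetrabromocyclohexa-2,5-dien-1-one (TBCO, 1.1 equiv), MeNO2, 0 °C → rt, dark
Reagents that add atoms: TBCO O=C1C(Br)=CC(Br)(Br)C=C1Br
Why: TBCO transfers Br+ reversibly to the electron-rich trisubstituted alkene, the tertiary hydroxyl opens the bromonium ion anti at its gem-dimethyl carbon, and tribromophenoxide takes up the proton. The closest known reaction type is the biomimetic bromonium-induced etherification of bishomoallylic tertiary alcohols with TBCO. The oxane closes in the 6-endo mode (6-endo-trig with respect to the alkene, Markovnikov opening of the bromonium ion) through a chair-like transition state. The new stereocenter C5 is controlled by the quaternary carbinol C2: anti addition in a chair makes the C5–Br bond equatorial, and the chair that holds the bulky cyclohexyl group equatorial and only the C2 methyl axial (syn-diaxial to an axial C6 methyl across O1) should be preferred, which gives the 2,5-trans, (2S,5R) ring. The step needs 6-endo over 5-exo regioselectivity and chemoselectivity; the gem-dimethyl terminus, which places the positive charge on the tertiary carbon, together with the ionising solvent secures the former. The substrate secures the latter because the cyclohexane is already saturated and halogenated and the secondary hydroxyl could only close a seven- or eight-membered ring.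

Compound list
1 | (4R)-4-benzyl-1,3-oxazolidin-2-one | O=C1OC[C@@H](Cc2ccccc2)N1 | starting material
2 | pent-4-enoyl chloride | C=CCCC(Cl)=O | starting material
3 | (4R)-4-benzyl-3-(pent-4-enoyl)-1,3-oxazolidin-2-one | C=CCCC(=O)N1C(=O)OC[C@H]1Cc1ccccc1 | intermediate
4 | 3-methylbut-3-en-1-ol | CC(=C)CCO | starting material
5 | 3-methylbut-3-enal | CC(=C)CC=O | intermediate
6 | Z-dibutylboron enolate of 3 | C=CC/C=C(\OB(CCCC)CCCC)N1C(=O)OC[C@H]1Cc1ccccc1 | intermediate (not isolated)
7 | dibutylboron aldolate of 8 | C=CC[C@H]([C@@H](OB(CCCC)CCCC)CC(C)=C)C(=O)N1C(=O)OC[C@H]1Cc1ccccc1 | intermediate (not isolated)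
8 | (4R)-4-benzyl-3-[(2R,3S)-3-hydroxy-5-methyl-2-(prop-2-en-1-yl)hex-5-enoyl]-1,3-oxazolidin-2-one | C=CC[C@H]([C@@H](O)CC(C)=C)C(=O)N1C(=O)OC[C@H]1Cc1ccccc1 | intermediate
9 | (4R)-4-benzyl-3-{[(1R,6S)-6-hydroxy-4-methylcyclohex-3-en-1-yl]carbonyl}-1,3-oxazolidin-2-one | CC1=CC[C@@H](C(=O)N2C(=O)OC[C@H]2Cc2ccccc2)[C@@H](O)C1 | intermediate
10 | (4R)-4-benzyl-3-{[(1R,2S,4R,5R)-5-chloro-2,4-dihydroxy-4-methylcyclohexyl]carbonyl}-1,3-oxazolidin-2-one | O=C(N1C(=O)OC[C@H]1Cc1ccccc1)[C@@H]2C[C@@H](Cl)[C@](C)(O)C[C@@H]2O | intermediate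
11 | (4R)-4-benzyl-3-{[(1R,2S,4R,5R)-4-bromo-5-chloro-2-hydroxy-4-methylcyclohexyl]carbonyl}-1,3-oxazolidin-2-one | O=C(N1C(=O)OC[C@H]1Cc1ccccc1)[C@@H]2C[C@@H](Cl)[C@](C)(Br)C[C@@H]2O | intermediate
12 | (4R)-4-benzyl-3-{[(1R,2S,4S,5S)-5-bromo-4-chloro-2-hydroxy-4-methylcyclohexyl]carbonyl}-1,3-oxazolidin-2-one | O=C(N1C(=O)OC[C@H]1Cc1ccccc1)[C@@H]2C[C@H](Br)[C@@](C)(Cl)C[C@@H]2O | intermediate
13 | (1R,2S,4S,5S)-5-bromo-4-chloro-2-hydroxy-N-methoxy-N,4-dimethylcyclohexane-1-carboxamide | CON(C)C(=O)[C@@H]1C[C@H](Br)[C@@](C)(Cl)C[C@@H]1O | intermediate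
14 | 1-[(1R,2S,4S,5S)-5-bromo-4-chloro-2-hydroxy-4-methylcyclohexyl]ethan-1-one | CC(=O)[C@@H]1C[C@H](Br)[C@@](C)(Cl)C[C@@H]1O | intermediate
15 | 5-bromo-2-methylpent-2-ene | CC(C)=CCCBr | starting material
16 | (4-methylpent-3-en-1-yl)magnesium bromide | CC(C)=CCC[Mg]Br | intermediate (not isolated)
17 | (1S,2R,4S,5S)-4-bromo-5-chloro-2-[(2S)-2-hydroxy-6-methylhept-5-en-2-yl]-5-methylcyclohexan-1-ol | CC(C)=CCC[C@](C)(O)[C@@H]1C[C@H](Br)[C@@](C)(Cl)C[C@@H]1O | intermediate
18 | (1S,2R,4S,5S)-4-bromo-2-[(2S,5R)-5-bromo-2,6,6-trimethyloxan-2-yl]-5-chloro-5-methylcyclohexan-1-ol | CC1(C)O[C@](C)([C@@H]2C[C@H](Br)[C@@](C)(Cl)C[C@@H]2O)CC[C@H]1Br | target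

Total step count: 11. Longest linear sequence: 10 steps (steps 1 and 3 to 11; step 2 supplies the aldehyde).

Steps most likely to fail

Step 6. The tertiary carbinol is deactivated by the neighbouring chlorine, so ionisation may be slow and the cation may lose a proton (elimination) or be captured on the wrong face (loss of retention). The fallback sets out from 9 and comes back at 11. The hydroxyl of 9 is silylated (TBSOTf, 2,6-lutidine) to the silyl ether F1. mCPBA should epoxidise F1 on the face opposite the axial silyloxy group to give the epoxide F2. LiBr in AcOH/THF opens F2 at the tertiary carbon in the trans-diaxial sense to the bromohydrin F3. SOCl2/pyridine then activates the secondary hydroxyl; the antiperiplanar bromine expels the chlorosulfite as a bromonium ion on the alpha face, and chloride reopens it from the other face to give the bromochloride silyl ether F4. Opening at the other carbon gives the silyl ether of 12, which is equally useful. HF·pyridine frees 11.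

Step 7. The halogen interchange is an equilibrium that may stop short of the diequatorial isomer, and the tertiary bromide may lose hydrogen bromide at the temperature needed. The fallback sets out from 11 and comes back at 18. Compound 11 is carried on unrearranged with the reagents of steps 8 to 10, giving the Weinreb amide F5, the methyl ketone F6 and the tertiary alcohol F7. TBCO closes the oxane to the diaxial dihalide F8. The interchange is then run as the last operation on F8 (MeNO2 or MeCN, 80 °C), where the oxanyl group locks the chair and the polar medium favours the diequatorial dihalide, giving 18.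

Step 11. Closure may go 5-exo to the oxolane with an exocyclic tertiary bromide, or the two bromonium faces may be poorly discriminated. The fallback sets out from 17 and comes back at 18. Shi epoxidation (D-fructose-derived ketone, KHSO5) should give the (R)-epoxide F9. Camphorsulfonic acid induces 5-exo opening with inversion to the oxolane carbinol F10. Thionyl bromide/pyridine ionises the tertiary carbinol with participation of the ring oxygen (bridged oxonium ion), and bromide opens it at the secondary carbon with a second inversion. This expands the ring to the oxane 18 with reagent-controlled configuration at C5.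

Further compounds
F1 | step 6 | (4R)-4-benzyl-3-{[(1R,6S)-6-[(tert-butyldimethylsilyl)oxy]-4-methylcyclohex-3-en-1-yl]carbonyl}-1,3-oxazolidin-2-one | CC1=CC[C@@H](C(=O)N2C(=O)OC[C@H]2Cc2ccccc2)[C@@H](O[Si](C)(C)C(C)(C)C)C1
F2 | step 6 | 3,4-epoxide of F1 with the oxirane oxygen on the ring face opposite to the acyl and silyloxy groups | O=C(N1C(=O)OC[C@H]1Cc1ccccc1)[C@@H]2C[C@H]3O[C@@]3(C)C[C@@H]2O[Si](C)(C)C(C)(C)C
F3 | step 6 | (4R)-4-benzyl-3-{[(1R,2S,4R,5R)-4-bromo-2-[(tert-butyldimethylsilyl)oxy]-5-hydroxy-4-methylcyclohexyl]carbonyl}-1,3-oxazolidin-2-one | O=C(N1C(=O)OC[C@H]1Cc1ccccc1)[C@@H]2C[C@@H](O)[C@](C)(Br)C[C@@H]2O[Si](C)(C)C(C)(C)C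
F4 | step 6 | (4R)-4-benzyl-3-{[(1R,2S,4R,5R)-4-bromo-2-[(tert-butyldimethylsilyl)oxy]-5-chloro-4-methylcyclohexyl]carbonyl}-1,3-oxazolidin-2-one | O=C(N1C(=O)OC[C@H]1Cc1ccccc1)[C@@H]2C[C@@H](Cl)[C@](C)(Br)C[C@@H]2O[Si](C)(C)C(C)(C)C
F5 | step 7 | (1R,2S,4R,5R)-4-bromo-5-chloro-2-hydroxy-N-methoxy-N,4-dimethylcyclohexane-1-carboxamide | CON(C)C(=O)[C@@H]1C[C@@H](Cl)[C@](C)(Br)C[C@@H]1O
F6 | step 7 | 1-[(1R,2S,4R,5R)-4-bromo-5-chloro-2-hydroxy-4-methylcyclohexyl]ethan-1-one | CC(=O)[C@@H]1C[C@@H](Cl)[C@](C)(Br)C[C@@H]1O
F7 | step 7 | (1S,2R,4R,5R)-5-bromo-4-chloro-2-[(2S)-2-hydroxy-6-methylhept-5-en-2-yl]-5-methylcyclohexan-1-ol | CC(C)=CCC[C@](C)(O)[C@@H]1C[C@@H](Cl)[C@](C)(Br)C[C@@H]1O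
F8 | step 7 | (1S,2R,4R,5R)-5-bromo-2-[(2S,5R)-5-bromo-2,6,6-trimethyloxan-2-yl]-4-chloro-5-methylcyclohexan-1-ol | CC1(C)O[C@](C)([C@@H]2C[C@@H](Cl)[C@](C)(Br)C[C@@H]2O)CC[C@H]1Br
F9 | step 11 | (1S,2R,4S,5S)-4-bromo-5-chloro-2-{(2S)-4-[(2R)-3,3-dimethyloxiran-2-yl]-2-hydroxybutan-2-yl}-5-methylcyclohexan-1-ol | CC1(C)O[C@@H]1CC[C@](C)(O)[C@@H]2C[C@H](Br)[C@@](C)(Cl)C[C@@H]2O
F10 | step 11 | (1S,2R,4S,5S)-4-bromo-5-chloro-2-[(2S,5S)-5-(2-hydroxypropan-2-yl)-2-methyloxolan-2-yl]-5-methylcyclohexan-1-ol | CC(C)(O)[C@@H]1CC[C@](C)(O1)[C@@H]2C[C@H](Br)[C@@](C)(Cl)C[C@@H]2O
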